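**Retrosynthetic overview**
- Target 17 comes from the (R)-lactone 16 by removal of three MOM groups; 16 comes from 4-arylcoumarin 15 by a ligand-controlled copper hydride conjugate reduction that sets C4, the only stereocenter.
- The lactone ring of 15 (O1, C2, C3, C4) is closed on hydroxybenzophenone 13 by acylation of the C8a–OH with a cumulated ylide and intramolecular Wittig olefination at the ketone carbon (future C4).
- The strategy rests on ring A (C4a, C5, C6, C7, C8, C8a; chroman-2-one numbering): oxygen on C8a and C7, the styryl group on C5 and C4 on C4a. This is the pattern left when a 1,1,3-trioxygenated butadiene (C8a, C8, C7, C6) adds across an aroyl alkyne C4a≡C5, so ring A is cut at C8a–C4a and C6–C5 into diene 9 and ynone 6.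
- Ynone 6 comes from Sonogashira coupling of vinyl iodide 3 with propargylic alcohol 4 (both from MOM-vanillin 2) and oxidation; diene 9 comes from methyl acetoacetate 7.
- Ring order: ring A (step 8), then the lactone ring (step 10); both guaiacyl rings come from vanillin.

Key step: step 8

Remark: C4 of the target is read as (R) (C4a > aryl > C3 > H); (R)-DTBM-SEGPHOS is assumed to deliver hydride to the Si face of C4 by analogy with simple 4-arylcoumarins, and the (S)-ligand is used if the sense proves opposite; in names, Ar = 3-methoxy-4-(methoxymethoxy)phenyl.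

**Step 1**
Reactants: 1 vanillin
Product: 2 3-methoxy-4-(methoxymethoxy)benzaldehyde
Conditions: MOMCl, i-Pr2NEt, CH2Cl2, 0 °C to rt
Reagents that add atoms: chloromethyl methyl ether (MOMCl), COCCl
Why: O-alkylation of the phenol (MOM protection) under amine base should be clean, since the aldehyde is inert to these conditions.

**Step 2**
Reactants: 2 3-methoxy-4-(methoxymethoxy)benzaldehyde
Product: 3 4-[(E)-2-iodoethenyl]-2-methoxy-1-(methoxymethoxy)benzene
Conditions: CrCl2 (6 equiv), CHI3 (2 equiv), THF, 0 °C to rt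
Reagents that add atoms: iodoform, IC(I)I
Why: Takai olefination, in which the geminal dichromium species from iodoform and divalent chromium chloride adds to the aromatic aldehyde and eliminates to the E-vinyl iodide; the aryl MOM ether is not affected.

**Step 3**
Reactants: 2 3-methoxy-4-(methoxymethoxy)benzaldehyde
Product: 4 rac-1-Ar-prop-2-yn-1-ol
Conditions: HC≡CMgBr (0.5 M in THF), THF, 0 °C; aqueous work-up
Reagents that add atoms: ethynylmagnesium bromide, C#C[Mg]Br
Why: Grignard 1,2-addition of the acetylide to the aldehyde; the carbinol center is racemic and is removed by the oxidation in step 5.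

**Step 4**
Reactants: 3 4-[(E)-2-iodoethenyl]-2-methoxy-1-(methoxymethoxy)benzene; 4 rac-1-Ar-prop-2-yn-1-ol
Product: 5 rac-(E)-1,5-bis(Ar)pent-4-en-2-yn-1-ol
Conditions: PdCl2(PPh3)2 (2 mol %), CuI (4 mol %), Et3N, THF (degassed), rt
Reagents that add atoms: none
Why: Sonogashira coupling of an alkenyl iodide with a terminal alkyne proceeds with retention of the E geometry and tolerates the free propargylic hydroxyl.

**Step 5**
Reactants: 5 rac-(E)-1,5-bis(Ar)pent-4-en-2-yn-1-ol
Product: 6 (E)-1,5-bis(Ar)pent-4-en-2-yn-1-one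
Conditions: Dess–Martin periodinane, CH2Cl2, 0 °C to rt
Reagents that add atoms: none
Why: Dess–Martin oxidation of a benzylic, propargylic secondary alcohol to the ynone under near-neutral conditions that leave the MOM ethers and the enyne alone.

**Step 6**
Reactants: 7 methyl acetoacetate
Product: 8 methyl 3-(trimethylsilyloxy)but-2-enoate (E/Z mixture)
Conditions: Me3SiCl, Et3N, hexane, rt
Reagents that add atoms: chlorotrimethylsilane, C[Si](C)(C)Cl
Why: O-silylation of the enol of the β-keto ester (silyl enol ether formation).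

**Step 7**
Reactants: 8 methyl 3-(trimethylsilyloxy)but-2-enoate
Product: 9 1-methoxy-1,3-bis(trimethylsilyloxy)buta-1,3-diene (E/Z mixture)
Conditions: LiN(i-Pr)2, THF, −78 °C; Me3SiCl, −78 °C to rt; used freshly distilled
Reagents that add atoms: chlorotrimethylsilane, C[Si](C)(C)Cl
Why: γ-Deprotonation of the silyloxy enoate gives the ester dienolate, and O-silylation of it gives the ketene acetal diene (silyl ketene acetal formation).

**Step 8**
Reactants: 6 (E)-1,5-bis(Ar)pent-4-en-2-yn-1-one; 9 1-methoxy-1,3-bis(trimethylsilyloxy)buta-1,3-diene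
Product: 12 {2,4-dihydroxy-6-[(E)-2-Ar-ethenyl]phenyl}(Ar)methanone, via cyclohexa-1,4-diene cycloadduct 10 (not isolated), via bis(trimethylsilyl) ether 11 (not isolated)
Conditions: 9 (2 equiv), toluene, 80 °C; then 10% aq. citric acid, THF, rt
Reagents that add atoms: none
Why: The electron-rich diene 9 and the ketone-polarized alkyne of 6 combine in an asynchronous Diels–Alder [4+2] cycloaddition (a Michael addition followed by Claisen-type closure leads to the same adduct), the diene CH2 (future C6) bonding to the alkyne β-carbon C5 and the ketene acetal carbon (future C8a) to the α-carbon C4a to give cyclohexa-1,4-diene 10. Adduct 10 then loses methanol by 1,4-elimination across C8a/C6 to aromatize to 11, and the aqueous citric acid cleaves both aryl silyl ethers (any unaromatized 10 is hydrolysed to the same resorcinol through its diketone tautomer). The closest known reaction type is the Diels–Alder/aromatization of 1,3-dioxygenated ketene acetal dienes with acetylenic ketones and esters, which delivers resorcinols. Ring A is closed by an intermolecular [4+2] cycloaddition that makes C8a–C4a and C6–C5 in one operation; no stereocenter survives (C8a of 10 is lost on aromatization) and the E styryl alkene is a spectator. The step needs regio- and chemoselectivity: the aroyl group makes C5 the electrophilic alkyne carbon and the diene has its largest HOMO coefficient at CH2, so the aroyl carbon ends between the C8a hydroxyl and the C5 styryl group; only the alkyne is directly conjugated to the carbonyl, so the styryl alkene is not attacked, and the absence of a Lewis acid disfavors closure through the central diene carbon onto the ketone.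

**Step 9**
Reactants: 12 {2,4-dihydroxy-6-[(E)-2-Ar-ethenyl]phenyl}(Ar)methanone
Product: 13 {2-hydroxy-4-(methoxymethoxy)-6-[(E)-2-Ar-ethenyl]phenyl}(Ar)methanone
Conditions: MOMCl (1.05 equiv), i-Pr2NEt (1.2 equiv), CH2Cl2, 0 °C
Reagents that add atoms: chloromethyl methyl ether (MOMCl), COCCl
Why: Chemoselective O-alkylation (MOM protection) of the C7 hydroxyl, which is para to the carbonyl, more acidic and unhindered, while the C8a hydroxyl is hydrogen-bonded to the ketone and flanked by the aroyl group.

**Step 10**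
Reactants: 13 {2-hydroxy-4-(methoxymethoxy)-6-[(E)-2-Ar-ethenyl]phenyl}(Ar)methanone
Product: 15 4-Ar-7-(methoxymethoxy)-5-[(E)-2-Ar-ethenyl]-2H-chromen-2-one, via aryl (triphenylphosphoranylidene)acetate 14 (not isolated)
Conditions: Ph3P=C=C=O (1.3 equiv), toluene, 110 °C
Reagents that add atoms: (triphenylphosphoranylidene)ketene, O=C=C=P(c1ccccc1)(c1ccccc1)c1ccccc1
Why: The phenol O–H adds across the cumulated ylide to give ester ylide 14, which closes by intramolecular Wittig olefination on the diaryl ketone to form the C3=C4 bond and the lactone ring, a known coumarin synthesis from o-hydroxyaryl ketones.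

**Step 11**
Reactants: 15 4-Ar-7-(methoxymethoxy)-5-[(E)-2-Ar-ethenyl]-2H-chromen-2-one
Product: 16 (4R)-4-Ar-7-(methoxymethoxy)-5-[(E)-2-Ar-ethenyl]chroman-2-one
Conditions: Cu(OAc)2·H2O (5 mol %), (R)-DTBM-SEGPHOS (5.5 mol %), (EtO)2MeSiH (1.5 equiv), t-BuOH (1.2 equiv), toluene, 0 °C to rt
Reagents that add atoms: none
Why: Copper hydride-catalysed asymmetric conjugate reduction, known for 4-arylcoumarins: the bisphosphine-ligated monovalent copper hydride delivers hydride to the Si face of C4 (C4a > aryl > C3) under ligand control to set (R), t-BuOH protonates the copper enolate, and the unactivated stilbene alkene is not hydrocuprated under these conditions.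

**Step 12**
Reactants: 16 (4R)-4-Ar-7-(methoxymethoxy)-5-[(E)-2-Ar-ethenyl]chroman-2-one
Product: 17 (4R)-7-hydroxy-4-(4-hydroxy-3-methoxyphenyl)-5-[(E)-2-(4-hydroxy-3-methoxyphenyl)ethenyl]chroman-2-one (CNP0277187.1)
Conditions: ZnBr2 (3.3 equiv), n-PrSH (6.6 equiv), CH2Cl2, 0 °C to rt
Reagents that add atoms: none
Why: Lewis acid-assisted thiolysis of the three aryl MOM acetals, in which the thiol traps the methoxymethyl cation; the medium is aprotic and alcohol-free so the lactone stays closed, and C4 carries no acidic hydrogen and is not epimerized.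

**Compound list**
1 | vanillin | COc1cc(C=O)ccc1O | starting material
2 | 3-methoxy-4-(methoxymethoxy)benzaldehyde | COCOc1ccc(C=O)cc1OC | intermediate
3 | 4-[(E)-2-iodoethenyl]-2-methoxy-1-(methoxymethoxy)benzene | COCOc1ccc(/C=C/I)cc1OC | intermediate
4 | rac-1-[3-methoxy-4-(methoxymethoxy)phenyl]prop-2-yn-1-ol | COCOc1ccc(C(O)C#C)cc1OC | intermediate
5 | rac-(E)-1,5-bis[3-methoxy-4-(methoxymethoxy)phenyl]pent-4-en-2-yn-1-ol | COCOc1ccc(C(O)C#C/C=C/c2ccc(OCOC)c(OC)c2)cc1OC | intermediate
6 | (E)-1,5-bis[3-methoxy-4-(methoxymethoxy)phenyl]pent-4-en-2-yn-1-one | O=C(c1ccc(OCOC)c(OC)c1)C#C/C=C/c1ccc(OCOC)c(OC)c1 | intermediate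
7 | methyl acetoacetate | COC(=O)CC(C)=O | starting material
8 | methyl 3-(trimethylsilyloxy)but-2-enoate (E/Z mixture) | COC(=O)C=C(C)O[Si](C)(C)C | intermediate
9 | 1-methoxy-1,3-bis(trimethylsilyloxy)buta-1,3-diene (E/Z mixture) | C=C(O[Si](C)(C)C)C=C(OC)O[Si](C)(C)C | intermediate
10 | {6-methoxy-2-[(E)-2-Ar-ethenyl]-4,6-bis(trimethylsilyloxy)cyclohexa-1,4-dien-1-yl}(Ar)methanone (racemic cycloadduct, not isolated) | COC1(O[Si](C)(C)C)C=C(O[Si](C)(C)C)CC(/C=C/c2ccc(OCOC)c(OC)c2)=C1C(=O)c1ccc(OCOC)c(OC)c1 | intermediate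
11 | {2-[(E)-2-Ar-ethenyl]-4,6-bis(trimethylsilyloxy)phenyl}(Ar)methanone (not isolated) | C[Si](C)(C)Oc1cc(O[Si](C)(C)C)c(C(=O)c2ccc(OCOC)c(OC)c2)c(/C=C/c2ccc(OCOC)c(OC)c2)c1 | intermediate
12 | {2,4-dihydroxy-6-[(E)-2-Ar-ethenyl]phenyl}(Ar)methanone | Oc1cc(O)c(C(=O)c2ccc(OCOC)c(OC)c2)c(/C=C/c2ccc(OCOC)c(OC)c2)c1 | intermediate
13 | {2-hydroxy-4-(methoxymethoxy)-6-[(E)-2-Ar-ethenyl]phenyl}(Ar)methanone | COCOc1cc(O)c(C(=O)c2ccc(OCOC)c(OC)c2)c(/C=C/c2ccc(OCOC)c(OC)c2)c1 | intermediate
14 | 2-(Ar-carbonyl)-5-(methoxymethoxy)-3-[(E)-2-Ar-ethenyl]phenyl (triphenylphosphoranylidene)acetate (not isolated) | COCOc1cc(OC(=O)C=P(c2ccccc2)(c2ccccc2)c2ccccc2)c(C(=O)c2ccc(OCOC)c(OC)c2)c(/C=C/c2ccc(OCOC)c(OC)c2)c1 | intermediate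
15 | 4-Ar-7-(methoxymethoxy)-5-[(E)-2-Ar-ethenyl]-2H-chromen-2-one | COCOc1cc(/C=C/c2ccc(OCOC)c(OC)c2)c2c(c1)OC(=O)C=C2c1ccc(OCOC)c(OC)c1 | intermediate
16 | (4R)-4-Ar-7-(methoxymethoxy)-5-[(E)-2-Ar-ethenyl]chroman-2-one | COc1cc(/C=C/c2cc(OCOC)cc3c2[C@@H](c2ccc(OCOC)c(OC)c2)CC(=O)O3)ccc1OCOC | intermediate
17 | (4R)-7-hydroxy-4-(4-hydroxy-3-methoxyphenyl)-5-[(E)-2-(4-hydroxy-3-methoxyphenyl)ethenyl]chroman-2-one | COc1cc(/C=C/c2cc(O)cc3c2[C@@H](c2ccc(O)c(OC)c2)CC(=O)O3)ccc1O | target

**Step count**
Total: 12 steps. Longest linear sequence: 9 steps (steps 1, 2, 4, 5, 8, 9, 10, 11, 12 from vanillin).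

**Steps most likely to fail**

Step 8 (key step). The diene may add only once at C5 and not close, may close through its central carbon onto the ketone, or the adduct may aromatize by loss of silanol and leave a methyl ether on C8a; the internal alkyne may also react so slowly that the diene decomposes first. The fallback builds nothing of ring A and instead makes the C5–vinyl bond by cross-coupling; it sets out from 3 and comes back at 13. Phloroglucinol and vanillic acid are joined by Friedel–Crafts acylation in P2O5/MeSO3H to (4-hydroxy-3-methoxyphenyl)(2,4,6-trihydroxyphenyl)methanone F1, where the symmetry of phloroglucinol removes any regiochemical question. MOMCl (2 equiv) with i-Pr2NEt should protect the two hydroxyls that are not hydrogen-bonded to the ketone and give [2,6-dihydroxy-4-(methoxymethoxy)phenyl](Ar)methanone F2. Tf2O (1 equiv) and pyridine in CH2Cl2 at low temperature should convert one of the two equivalent ortho hydroxyls into the mono-triflate F3, the other staying hydrogen-bonded to the carbonyl. Separately, Miyaura borylation of 3 (B2pin2, PdCl2(PPh3)2, KOPh, toluene, 50 °C) gives the (E)-styryl pinacol boronate F4. Suzuki–Miyaura coupling of F3 with F4 (Pd(PPh3)4, K3PO4, dioxane/H2O, 80 °C) then gives 13.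

Step 11. The C5 styryl group lies peri to C4 and may block approach of the bulky ligated copper hydride or lower the facial discrimination, and excess silane may reduce the lactone carbonyl. The fallback replaces asymmetric catalysis by resolution; it sets out from 15 and comes back at 16. Conjugate reduction with a small achiral catalyst (Cu(OAc)2·H2O, 1,2-bis(diphenylphosphino)benzene, polymethylhydrosiloxane, t-BuOH, toluene) should give the racemic tri-MOM lactone F5. Preparative HPLC on an amylose tris(3,5-dimethylphenylcarbamate) phase separates it into 16 and the (S)-lactone F6, which is set aside.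

Step 10. Acylation of the hindered, hydrogen-bonded phenol may be slow, and ring closure onto a ketone with two ortho substituents may be slower than decomposition of the ylide. The fallback replaces phosphorus olefination by an aldol condensation; it sets out from 13 and comes back at 15. Ac2O, pyridine and catalytic DMAP give the aryl acetate F7. LiN(SiMe3)2 in THF at −78 °C forms the ester enolate, which adds intramolecularly to the ketone to give the racemic 4-hydroxy-4-arylchroman-2-one F8. Dehydration with SOCl2 and pyridine at 0 °C gives 15.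

**Further compounds**
F1 | step 8 | (4-hydroxy-3-methoxyphenyl)(2,4,6-trihydroxyphenyl)methanone | COc1cc(C(=O)c2c(O)cc(O)cc2O)ccc1O
F2 | step 8 | [2,6-dihydroxy-4-(methoxymethoxy)phenyl][3-methoxy-4-(methoxymethoxy)phenyl]methanone | COCOc1cc(O)c(C(=O)c2ccc(OCOC)c(OC)c2)c(O)c1
F3 | step 8 | 3-hydroxy-2-[3-methoxy-4-(methoxymethoxy)benzoyl]-5-(methoxymethoxy)phenyl trifluoromethanesulfonate | COCOc1cc(O)c(C(=O)c2ccc(OCOC)c(OC)c2)c(OS(=O)(=O)C(F)(F)F)c1
F4 | step 8 | 2-[(E)-2-[3-methoxy-4-(methoxymethoxy)phenyl]ethenyl]-4,4,5,5-tetramethyl-1,3,2-dioxaborolane | COCOc1ccc(/C=C/B2OC(C)(C)C(C)(C)O2)cc1OC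
F5 | step 11 | rac-4-Ar-7-(methoxymethoxy)-5-[(E)-2-Ar-ethenyl]chroman-2-one | COc1cc(/C=C/c2cc(OCOC)cc3c2C(c2ccc(OCOC)c(OC)c2)CC(=O)O3)ccc1OCOC
F6 | step 11 | (4S)-4-Ar-7-(methoxymethoxy)-5-[(E)-2-Ar-ethenyl]chroman-2-one | COc1cc(/C=C/c2cc(OCOC)cc3c2[C@H](c2ccc(OCOC)c(OC)c2)CC(=O)O3)ccc1OCOC
F7 | step 10 | 2-(Ar-carbonyl)-5-(methoxymethoxy)-3-[(E)-2-Ar-ethenyl]phenyl acetate | CC(=O)Oc1cc(OCOC)cc(/C=C/c2ccc(OCOC)c(OC)c2)c1C(=O)c1ccc(OCOC)c(OC)c1
F8 | step 10 | rac-4-hydroxy-4-Ar-7-(methoxymethoxy)-5-[(E)-2-Ar-ethenyl]chroman-2-one | COCOc1cc(/C=C/c2ccc(OCOC)c(OC)c2)c2c(c1)OC(=O)CC2(O)c1ccc(OCOC)c(OC)c1
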